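**Retrosynthetic overview**
- The target is a C2-symmetric 2,2'-bi(hydroxy-1,4-benzoquinone). Each hydroxyquinone is traced back to its methoxymethyl (MOM) ether and then to a para-methoxyphenol (oxidative demethylation, acetal hydrolysis).
- Key disconnection, two-directional: both six-membered carbocycles are cut at once into alkyne + CO + alkoxy(alkenyl)carbene (Dötz benzannulation). Each ring closes through the bond between the carbonyl carbon next to the inter-ring bond (CO-derived) and the methyl-bearing ring carbon.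
- Enabling feature: the four contiguous carbons ArCH2CH2–C=C(ring)–C(ring')=C–CH2CH2Ar around the inter-ring bond are a masked buta-1,3-diyne. In each ring the para pair of C=O carbons is CO plus the carbene carbon, and the C(OH)=C(CH3) unit is a 1-oxygenated prop-1-enyl group.
- Diyne: Eglinton homocoupling joins two molecules of 4-(2-methoxyphenyl)but-1-yne (from 2-methoxybenzyl bromide + lithiated silylpropyne). Carbene complex: from the Z MOM enol ether of propanal, Cr(CO)6 and Me3OBF4.
- Ring order: both quinone carbocycles are formed simultaneously in the key step; the two anisole rings are bought.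

Key step: step 6

Assumption: the inter-ring axis of the target is drawn without a descriptor and is taken as racemic; metal carbonyls are written with Cr=C=O double bonds purely as a SMILES drawing convention.

Step 1
Reactants: 1 trimethyl(prop-1-yn-1-yl)silane; 2 1-(bromomethyl)-2-methoxybenzene (2-methoxybenzyl bromide)
Product: 4 [4-(2-methoxyphenyl)but-1-yn-1-yl]trimethylsilane, via silylpropargyllithium 3 (not isolated)
Conditions: n-BuLi, THF, −78 °C; then 2, −78 °C to rt
Reagents that add atoms: none
Why: SN2 alkylation of lithiated 1-(trimethylsilyl)propyne by a benzylic bromide; the silyl group blocks the alkyne terminus and steers attack to the propargylic carbon.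

Step 2
Reactants: 4 [4-(2-methoxyphenyl)but-1-yn-1-yl]trimethylsilane (2 equiv)
Product: 6 1,8-bis(2-methoxyphenyl)octa-3,5-diyne, via terminal alkyne 5 (not isolated)
Conditions: K2CO3 (cat.), MeOH/pyridine (1:1), rt; then Cu(OAc)2 (3 equiv), 50 °C
Reagents that add atoms: none
Why: Methanolysis of the alkynyl C–Si bond frees the terminal alkyne 5, and Eglinton (Glaser-type) oxidative homocoupling then joins two molecules of 5 through their terminal sp carbons, so that two molecules of 4 give one molecule of the symmetric 1,3-diyne 6 in one pot.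

Step 3
Reactants: 7 prop-2-en-1-ol (allyl alcohol)
Product: 8 3-(methoxymethoxy)prop-1-ene
Conditions: MOMCl, i-Pr2NEt, CH2Cl2, 0 °C to rt; fractional distillation
Reagents that add atoms: chloromethyl methyl ether (MOMCl), COCCl
Why: O-alkylation of the alcohol by the reactive α-chloro ether (MOM acetal formation).

Step 4
Reactants: 8 3-(methoxymethoxy)prop-1-ene
Product: 9 (1Z)-1-(methoxymethoxy)prop-1-ene
Conditions: KOt-Bu (0.2 equiv), DMSO, rt
Reagents that add atoms: none
Why: Base-catalysed allyl-to-propenyl ether isomerisation; the cation-chelated cis allyl anion should give the Z enol ether under kinetic control.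

Step 5
Reactants: 9 (1Z)-1-(methoxymethoxy)prop-1-ene; 10 hexacarbonylchromium, Cr(CO)6
Product: 13 pentacarbonyl[(2Z)-1-methoxy-2-(methoxymethoxy)but-2-en-1-ylidene]chromium, via vinyllithium 11 (not isolated), via lithium acylchromate 12 (not isolated)
Conditions: s-BuLi, THF, −78 °C; Cr(CO)6, THF, −78 °C to rt; then Me3OBF4, CH2Cl2, 0 °C
Reagents that add atoms: trimethyloxonium tetrafluoroborate (Me3OBF4), C[O+](C)C.F[B-](F)(F)F
Why: MOM-directed α-lithiation of the Z enol ether with retention of alkene geometry, addition of the vinyllithium to a CO ligand and O-methylation of the acylchromate is the Fischer carbene synthesis.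

Step 6
Reactants: 6 1,8-bis(2-methoxyphenyl)octa-3,5-diyne; 13 pentacarbonyl[(2Z)-1-methoxy-2-(methoxymethoxy)but-2-en-1-ylidene]chromium (2.5 equiv)
Product: 15 5,5'-dimethoxy-4,4'-bis(methoxymethoxy)-6,6'-bis[2-(2-methoxyphenyl)ethyl]-3,3'-dimethyl-[1,1'-biphenyl]-2,2'-diol, via alkynylphenol 14 (not isolated)
Conditions: THF (0.05 M), 55 °C, Ar; then air, MeCN, rt
Reagents that add atoms: none
Why: Loss of CO from 13 opens a site for one triple bond of 6, which inserts into the Cr=C bond; CO insertion then gives a chromium-bound dienylketene that closes the six-membered carbocycle by bonding its ketene (CO-derived) carbon to the methyl-bearing alkene carbon and tautomerises to the phenol, after which the aryl alkyne 14 repeats the sequence at the second triple bond with a second molecule of 13. The closest known reaction type is the Dötz benzannulation, including its twofold use on 1,4-disubstituted buta-1,3-diynes to give 2,2'-biphenols. Both rings close in the same mode, a 6π-electrocyclisation of a cis-dienylketene, made easy because the Z geometry of 13 puts hydrogen and not methyl on the inner face of the reacting alkene carbon. No stereocentre is formed; the tetra-ortho-substituted biaryl axis arises as a racemate, in line with the target being drawn without an axial descriptor. The step needs each alkyne to insert so that the carbene carbon bonds to the CH2CH2Ar-bearing carbon and the CO-derived carbon ends next to the inter-ring bond; the conjugated alkynyl group in the first annulation and the bulky 2,6-disubstituted aryl group in the second are expected to take the position next to the CO-derived carbon, as diynes and aryl alkyl alkynes do in this reaction. Benzannulation is preferred over cyclopentannulation for alkenyl chromium carbenes in THF.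

Step 7
Reactants: 15 5,5'-dimethoxy-4,4'-bis(methoxymethoxy)-6,6'-bis[2-(2-methoxyphenyl)ethyl]-3,3'-dimethyl-[1,1'-biphenyl]-2,2'-diol
Product: 16 5,5'-bis(methoxymethoxy)-3,3'-bis[2-(2-methoxyphenyl)ethyl]-6,6'-dimethyl-2,2'-bi(1,4-benzoquinone)
Conditions: PhI(OAc)2 (2.4 equiv), MeCN/H2O (2:1), 0 °C
Reagents that add atoms: water, O
Why: Hypervalent-iodine oxidative demethylation of a para-methoxyphenol (water adds at the methoxy-bearing carbon, methanol is lost) should give the para-quinone; the anisole rings have no free phenol and the MOM acetal should survive the weakly acidic medium.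

Step 8
Reactants: 16 5,5'-bis(methoxymethoxy)-3,3'-bis[2-(2-methoxyphenyl)ethyl]-6,6'-dimethyl-2,2'-bi(1,4-benzoquinone)
Product: 17 5,5'-dihydroxy-3,3'-bis[2-(2-methoxyphenyl)ethyl]-6,6'-dimethyl-2,2'-bi(1,4-benzoquinone) (CNP0293637.0)
Conditions: 2 M HCl (aq), THF, 40 °C
Reagents that add atoms: none
Why: Acid hydrolysis of the MOM acetal of a vinylogous acid (2-alkoxyquinone) is fast and should leave the aryl methyl ethers untouched.

**Compound list**
1 | trimethyl(prop-1-yn-1-yl)silane | CC#C[Si](C)(C)C | starting material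
2 | 1-(bromomethyl)-2-methoxybenzene | COc1ccccc1CBr | starting material
3 | [3-(trimethylsilyl)prop-2-yn-1-yl]lithium | [Li]CC#C[Si](C)(C)C | intermediate
4 | [4-(2-methoxyphenyl)but-1-yn-1-yl]trimethylsilane | COc1ccccc1CCC#C[Si](C)(C)C | intermediate
5 | 1-(but-3-yn-1-yl)-2-methoxybenzene | COc1ccccc1CCC#C | intermediate
6 | 1,8-bis(2-methoxyphenyl)octa-3,5-diyne | COc1ccccc1CCC#CC#CCCc1ccccc1OC | intermediate
7 | prop-2-en-1-ol | C=CCO | starting material
8 | 3-(methoxymethoxy)prop-1-ene | C=CCOCOC | intermediate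
9 | (1Z)-1-(methoxymethoxy)prop-1-ene | C/C=C\OCOC | intermediate
10 | hexacarbonylchromium, Cr(CO)6 | O=C=[Cr](=C=O)(=C=O)(=C=O)(=C=O)=C=O | starting material
11 | [(1Z)-1-(methoxymethoxy)prop-1-en-1-yl]lithium | [Li]/C(OCOC)=C/C | intermediate
12 | lithium pentacarbonyl[(2Z)-2-(methoxymethoxy)-1-oxidobut-2-en-1-ylidene]chromate | [Li+].[O-]C(/C(OCOC)=C/C)=[Cr](=C=O)(=C=O)(=C=O)(=C=O)=C=O | intermediate
13 | pentacarbonyl[(2Z)-1-methoxy-2-(methoxymethoxy)but-2-en-1-ylidene]chromium | COC(/C(OCOC)=C/C)=[Cr](=C=O)(=C=O)(=C=O)(=C=O)=C=O | intermediate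
14 | 4-methoxy-3-(methoxymethoxy)-5-[2-(2-methoxyphenyl)ethyl]-6-[4-(2-methoxyphenyl)but-1-yn-1-yl]-2-methylphenol | COc1ccccc1CCC#Cc1c(O)c(C)c(OCOC)c(OC)c1CCc1ccccc1OC | intermediate
15 | 5,5'-dimethoxy-4,4'-bis(methoxymethoxy)-6,6'-bis[2-(2-methoxyphenyl)ethyl]-3,3'-dimethyl-[1,1'-biphenyl]-2,2'-diol (racemic axis) | COc1ccccc1CCc1c(OC)c(OCOC)c(C)c(O)c1-c1c(O)c(C)c(OCOC)c(OC)c1CCc1ccccc1OC | intermediate
16 | 5,5'-bis(methoxymethoxy)-3,3'-bis[2-(2-methoxyphenyl)ethyl]-6,6'-dimethyl-2,2'-bi(1,4-benzoquinone) | COc1ccccc1CCC1=C(C2=C(CCc3ccccc3OC)C(=O)C(OCOC)=C(C)C2=O)C(=O)C(C)=C(OCOC)C1=O | intermediate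
17 | 5,5'-dihydroxy-3,3'-bis[2-(2-methoxyphenyl)ethyl]-6,6'-dimethyl-2,2'-bi(1,4-benzoquinone) | COc1ccccc1CCC1=C(C2=C(CCc3ccccc3OC)C(=O)C(O)=C(C)C2=O)C(=O)C(C)=C(O)C1=O | target

**Step count and risks**
Total steps: 8. Longest linear sequence: 6 steps (steps 3, 4, 5, 6, 7, 8 from allyl alcohol); the diyne branch (steps 1, 2) joins at step 6.

Steps most likely to fail:

1. Step 6. What may go wrong: alkyne insertion in the wrong orientation in one or both annulations, which would scramble the methyl/oxygen pattern relative to the inter-ring bond, or stalling after the first annulation at the hindered aryl alkyne. Fallback (sets out from 2, comes back at 17): a classical two-directional biaryl route that makes the inter-ring bond first and needs no insertion regiocontrol. Compound 2 is heated with PPh3 in toluene to give (2-methoxybenzyl)triphenylphosphonium bromide F1. Commercial 1,2,4-trimethoxybenzene is lithiated between its 2- and 4-methoxy groups (n-BuLi, THF, 0 °C) and methylated with MeI to 1,2,4-trimethoxy-3-methylbenzene F2. Oxidative arene homocoupling para to the 2-methoxy group (PhI(OCOCF3)2, BF3·OEt2, CH2Cl2, −40 °C) should give 2,2',4,4',5,5'-hexamethoxy-3,3'-dimethyl-1,1'-biphenyl F3. Twofold Rieche formylation (Cl2CHOMe, TiCl4, CH2Cl2, 0 °C) at the only free ring positions gives 3,3',4,4',6,6'-hexamethoxy-5,5'-dimethyl-[1,1'-biphenyl]-2,2'-dicarbaldehyde F4. Twofold Wittig olefination with the ylide from F1 (NaHMDS, THF) gives 3,3',4,4',6,6'-hexamethoxy-2,2'-bis[2-(2-methoxyphenyl)ethenyl]-5,5'-dimethyl-1,1'-biphenyl F5 (alkene geometry irrelevant). Hydrogenation (H2, Pd/C, EtOAc) gives 3,3',4,4',6,6'-hexamethoxy-2,2'-bis[2-(2-methoxyphenyl)ethyl]-5,5'-dimethyl-1,1'-biphenyl F6. Oxidative demethylation with (NH4)2Ce(NO3)6 in MeCN/H2O converts each 1,2,4-trimethoxyarene into the 2-methoxy-1,4-quinone, giving 5,5'-dimethoxy-3,3'-bis[2-(2-methoxyphenyl)ethyl]-6,6'-dimethyl-2,2'-bi(1,4-benzoquinone) F7. Hydrolysis of the vinylogous esters (NaOH, aq. MeOH, then HCl) gives 17.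

2. Step 5. What may go wrong: deprotonation at the allylic methyl group instead of the vinylic α-position, or decomposition of the electron-rich α-alkoxyalkenyl carbene complex during O-methylation and purification. Fallback (sets out from 6 and 10, comes back at 17): carry the ring oxygen in after the annulation. Commercial (E)-1-bromoprop-1-ene is lithiated (t-BuLi, Et2O, −78 °C), added to 10 and methylated with Me3OBF4 to give pentacarbonyl[(2E)-1-methoxybut-2-en-1-ylidene]chromium F8. Twofold benzannulation with 6 under the conditions of step 6 should give 5,5'-dimethoxy-6,6'-bis[2-(2-methoxyphenyl)ethyl]-3,3'-dimethyl-[1,1'-biphenyl]-2,2'-diol F9. PhI(OAc)2 in aqueous MeCN gives 3,3'-bis[2-(2-methoxyphenyl)ethyl]-6,6'-dimethyl-2,2'-bi(1,4-benzoquinone) F10. Nucleophilic epoxidation (H2O2, Na2CO3, aq. EtOH) of the less substituted, CH-bearing quinone double bonds gives the 5,6:5',6'-bis-epoxide F11 as a diastereomer mixture. Acid (H2SO4 in AcOH, rt) isomerises each epoxyquinone to the hydroxyquinone, giving 17.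

3. Step 7. What may go wrong: over-oxidation spreading to the biaryl or anisole rings, or partial loss of the MOM groups in the acidic medium leading to mixtures. Fallback (sets out from 15, comes back at 17): reverse the order of unmasking and change the oxidation mode. Compound 15 is treated with HCl in MeOH/THF to remove both MOM groups, giving 5,5'-dimethoxy-6,6'-bis[2-(2-methoxyphenyl)ethyl]-3,3'-dimethyl-[1,1'-biphenyl]-2,2',4,4'-tetrol F12, in which the methoxy group of each ring has one free hydroxyl ortho and one para to it. Periodate oxidative demethylation (NaIO4, aq. MeCN, 0 °C) should remove that methyl group as methanol; whether the ring passes through the ortho-quinone or the para-quinone, the two are tautomers of the same hydroxyquinone, so 17 should result directly.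

**Further compounds**
F1 | step 6 | (2-methoxybenzyl)triphenylphosphonium bromide | COc1ccccc1C[P+](c1ccccc1)(c1ccccc1)c1ccccc1.[Br-]
F2 | step 6 | 1,2,4-trimethoxy-3-methylbenzene | COc1ccc(OC)c(C)c1OC
F3 | step 6 | 2,2',4,4',5,5'-hexamethoxy-3,3'-dimethyl-1,1'-biphenyl | COc1cc(-c2cc(OC)c(OC)c(C)c2OC)c(OC)c(C)c1OC
F4 | step 6 | 3,3',4,4',6,6'-hexamethoxy-5,5'-dimethyl-[1,1'-biphenyl]-2,2'-dicarbaldehyde | COc1c(C=O)c(-c2c(C=O)c(OC)c(OC)c(C)c2OC)c(OC)c(C)c1OC
F5 | step 6 | 3,3',4,4',6,6'-hexamethoxy-2,2'-bis[2-(2-methoxyphenyl)ethenyl]-5,5'-dimethyl-1,1'-biphenyl (E/Z mixture) | COc1ccccc1C=Cc1c(OC)c(OC)c(C)c(OC)c1-c1c(C=Cc2ccccc2OC)c(OC)c(OC)c(C)c1OC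
F6 | step 6 | 3,3',4,4',6,6'-hexamethoxy-2,2'-bis[2-(2-methoxyphenyl)ethyl]-5,5'-dimethyl-1,1'-biphenyl | COc1ccccc1CCc1c(OC)c(OC)c(C)c(OC)c1-c1c(CCc2ccccc2OC)c(OC)c(OC)c(C)c1OC
F7 | step 6 | 5,5'-dimethoxy-3,3'-bis[2-(2-methoxyphenyl)ethyl]-6,6'-dimethyl-2,2'-bi(1,4-benzoquinone) | COc1ccccc1CCC1=C(C2=C(CCc3ccccc3OC)C(=O)C(OC)=C(C)C2=O)C(=O)C(C)=C(OC)C1=O
F8 | step 5 | pentacarbonyl[(2E)-1-methoxybut-2-en-1-ylidene]chromium | COC(/C=C/C)=[Cr](=C=O)(=C=O)(=C=O)(=C=O)=C=O
F9 | step 5 | 5,5'-dimethoxy-6,6'-bis[2-(2-methoxyphenyl)ethyl]-3,3'-dimethyl-[1,1'-biphenyl]-2,2'-diol | COc1ccccc1CCc1c(OC)cc(C)c(O)c1-c1c(O)c(C)cc(OC)c1CCc1ccccc1OC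
F10 | step 5 | 3,3'-bis[2-(2-methoxyphenyl)ethyl]-6,6'-dimethyl-2,2'-bi(1,4-benzoquinone) | COc1ccccc1CCC1=C(C2=C(CCc3ccccc3OC)C(=O)C=C(C)C2=O)C(=O)C(C)=CC1=O
F11 | step 5 | 5,6:5',6'-bis-epoxide of F10 (diastereomer mixture) | COc1ccccc1CCC1=C(C2=C(CCc3ccccc3OC)C(=O)C3OC3(C)C2=O)C(=O)C2(C)OC2C1=O
F12 | step 7 | 5,5'-dimethoxy-6,6'-bis[2-(2-methoxyphenyl)ethyl]-3,3'-dimethyl-[1,1'-biphenyl]-2,2',4,4'-tetrol | COc1ccccc1CCc1c(OC)c(O)c(C)c(O)c1-c1c(O)c(C)c(O)c(OC)c1CCc1ccccc1OC
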